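The six-membered ring (numbered C5–C10 as in elemanes: C10 quaternary, C8 acyloxy, C6 carbinol) is made last, from an open-chain dienynol. C10 (methyl, vinyl) and C5 (hydroxymethylvinyl) are vicinal allylic termini, the retron of a [3,3] shift; the C8 carbinol beside the C7 propenyl arm is a carbonyl-ene retron. In one pot an anionic oxy-Cope rearrangement breaks a sacrificial C3–C8 bond, forges C5–C10 and unveils the C8 aldehyde, which closes the ring on a prenyl group (C7–C8), setting C5, C7, C8 and C10. The precursor is an acyclic secondary alcohol with two stereocentres: C8, lost and remade, and C6, carried epimeric and inverted late by lactonisation.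

Key step: step 10

Remark: the antipode of each chiral catalyst (TRIP, ProPhenol) is to be confirmed on a model aldehyde so that the stated carbinol configuration results; the target is a cis-γ-hydroxy acid with a γ-hydroxy ester side chain and is assumed isolable if kept cold near pH 5–7, since acid would close the C6/C12 lactone and base would cleave the side chain.

Step 1
Reactants: 1 (Z)-3-methylpent-2-en-4-yn-1-ol
Product: 3 (Z)-5-(tert-butyldimethylsilyl)-3-methylpent-2-en-4-yn-1-ol, via bis-silylated enynol 2 (not isolated)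
Conditions: n-BuLi (2.1 equiv), THF, −78 °C; TBSCl (2.2 equiv), −78 °C to rt; then 1 M HCl, THF, rt
Reagents that add atoms: tert-butyldimethylsilyl chloride, CC(C)(C)[Si](C)(C)Cl
Why: The dianion is silylated at oxygen and at the acetylide carbon and dilute acid then cleaves only the silyl ether (C-silylation of an acetylide, selective O-desilylation), the Z alkene being untouched.

Step 2
Reactants: 3 (Z)-5-(tert-butyldimethylsilyl)-3-methylpent-2-en-4-yn-1-ol
Product: 4 (Z)-5-(tert-butyldimethylsilyl)-3-methylpent-2-en-4-ynal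
Conditions: MnO2 (excess), CH2Cl2, rt
Reagents that add atoms: none
Why: MnO2 oxidises the allylic alcohol to the enal under neutral conditions that should keep the Z geometry (allylic alcohol oxidation).

Step 3
Reactants: 4 (Z)-5-(tert-butyldimethylsilyl)-3-methylpent-2-en-4-ynal; 5 allenylboronic acid pinacol ester
Product: 6 (4R,5Z)-8-(tert-butyldimethylsilyl)-6-methyloct-5-ene-1,7-diyn-4-ol
Conditions: 5 (1.5 equiv), (R)-TRIP (5 mol%), 4 Å MS, toluene, −20 °C
Reagents that add atoms: none
Why: Chiral phosphoric acid-catalysed propargylation by the allenylboronate through a closed six-membered transition state should set the 4R carbinol (future C8) under catalyst control (asymmetric carbonyl propargylation).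

Step 4
Reactants: 6 (4R,5Z)-8-(tert-butyldimethylsilyl)-6-methyloct-5-ene-1,7-diyn-4-ol
Product: 7 (4R,5Z)-8-(tert-butyldimethylsilyl)-6-methyl-4-(triethylsilyloxy)oct-5-ene-1,7-diyne
Conditions: TESCl, imidazole, DMF, 0 °C
Reagents that add atoms: chlorotriethylsilane, CC[Si](CC)(CC)Cl
Why: Silyl ether formation masks the C8 hydroxyl for the organozinc, hydride and alkylation steps that follow.

Step 5
Reactants: 7 (4R,5Z)-8-(tert-butyldimethylsilyl)-6-methyl-4-(triethylsilyloxy)oct-5-ene-1,7-diyne; 8 3-methylbut-2-enal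
Product: 9 (4S,8R,9Z)-12-(tert-butyldimethylsilyl)-2,10-dimethyl-8-(triethylsilyloxy)dodeca-2,9-diene-5,11-diyn-4-ol
Conditions: 8 (3 equiv), (R,R)-ProPhenol (20 mol%), ZnMe2 (3 equiv), Ph3PO (40 mol%), toluene, 4 °C
Reagents that add atoms: none
Why: Zinc–ProPhenol-catalysed addition of the terminal alkyne to the enal should set the 4S carbinol (future C6, deliberately epimeric to the target) by catalyst control, the remote C8 centre having no say (asymmetric alkynylation of an aldehyde).

Step 6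
Reactants: 9 (4S,8R,9Z)-12-(tert-butyldimethylsilyl)-2,10-dimethyl-8-(triethylsilyloxy)dodeca-2,9-diene-5,11-diyn-4-ol
Product: 11 (4S,5Z,8R,9Z)-12-(tert-butyldimethylsilyl)-6-iodo-2,10-dimethyl-8-(triethylsilyloxy)dodeca-2,5,9-trien-11-yn-4-ol, via alkenylalanate 10 (not isolated)
Conditions: NaAlH2(OCH2CH2OMe)2, THF, 0 °C to rt; then I2, THF, −78 °C
Reagents that add atoms: iodine, [I][I]
Why: The propargylic alkoxide directs a trans-hydroalumination that puts aluminium on the distal alkyne carbon cis to the carbinol, and iodine cleaves the C–Al bond with retention (directed hydroalumination–iodination), which fixes the C4=C5 geometry.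

Step 7
Reactants: 11 (4S,5Z,8R,9Z)-12-(tert-butyldimethylsilyl)-6-iodo-2,10-dimethyl-8-(triethylsilyloxy)dodeca-2,5,9-trien-11-yn-4-ol
Product: 12 (4S,5Z,8R,9Z)-12-(tert-butyldimethylsilyl)-6-(hydroxymethyl)-2,10-dimethyl-8-(triethylsilyloxy)dodeca-2,5,9-trien-11-yn-4-ol
Conditions: Bu3SnCH2OH, Pd(PPh3)4 (10 mol%), dioxane, 90 °C
Reagents that add atoms: (tributylstannyl)methanol, CCCC[Sn](CCCC)(CCCC)CO
Why: Stille coupling of the alkenyl iodide proceeds with retention and so places C15 cis to C6 and the chain to C8 trans to it.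

Step 8
Reactants: 12 (4S,5Z,8R,9Z)-12-(tert-butyldimethylsilyl)-6-(hydroxymethyl)-2,10-dimethyl-8-(triethylsilyloxy)dodeca-2,5,9-trien-11-yn-4-ol
Product: 13 bis(4-methoxybenzyl) ether of 12
Conditions: NaH, 4-methoxybenzyl chloride, Bu4NI (cat.), THF–DMF, 0 °C to rt
Reagents that add atoms: 4-methoxybenzyl chloride, COc1ccc(CCl)cc1
Why: Williamson etherification of both hydroxyls gives ethers stable to base and fluoride, the C6 ether being needed as a non-donating group in the key step.

Step 9
Reactants: 13 bis(4-methoxybenzyl) ether of 12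
Product: 14 (4S,5Z,8R,9Z)-12-(tert-butyldimethylsilyl)-4-(4-methoxybenzyloxy)-6-[(4-methoxybenzyloxy)methyl]-2,10-dimethyldodeca-2,5,9-trien-11-yn-8-ol (numbering of 12 retained)
Conditions: PPTS, MeOH–CH2Cl2, 0 °C
Reagents that add atoms: none
Why: Mild acid methanolysis removes the triethylsilyl ether much faster than it touches the benzylic ethers or the C-silyl alkyne (selective silyl ether cleavage).

Step 10
Reactants: 14 (4S,5Z,8R,9Z)-12-(tert-butyldimethylsilyl)-4-(4-methoxybenzyloxy)-6-[(4-methoxybenzyloxy)methyl]-2,10-dimethyldodeca-2,5,9-trien-11-yn-8-ol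
Product: 17 (1S,2R,3R,4S,5S)-5-[(tert-butyldimethylsilyl)ethynyl]-3-(4-methoxybenzyloxy)-4-{3-[(4-methoxybenzyl)oxy]prop-1-en-2-yl}-5-methyl-2-(prop-1-en-2-yl)cyclohexan-1-ol, via potassium enolate 15 (not isolated), via aldehyde 16 (not isolated)
Conditions: KH (1.3 equiv), 18-crown-6 (1.3 equiv), THF, 0 °C to rt; AcOH (1.5 equiv), −78 °C; solvent changed to CH2Cl2; AlMe2Cl (2.5 equiv), −78 to −30 °C
Reagents that add atoms: none
Why: KH with 18-crown-6 gives the free C8 alkoxide, whose 1,5-diene C10=C9–C8(O−)–C3–C4=C5 undergoes an oxyanion-accelerated [3,3] shift through a chair that joins C5 to C10, cuts the sacrificial C3–C8 bond and leaves the C8 aldehyde as enolate 15; acetic acid releases aldehyde 16 and AlMe2Cl then drives a carbonyl-ene reaction in which C8 bonds to C7 of the prenyl group while a methyl hydrogen passes to oxygen. The closest known reaction types are the anionic oxy-Cope rearrangement and one-pot oxy-Cope/carbonyl-ene cascades used for terpenoid rings. The only ring closed is the cyclohexane C5–C10, formed in the ene step as a six-membered chair closure with the reacting alkene outside the ring. C10 and C5 are set by the chair of the [3,3] shift: the Z enyne forces the C8 oxide equatorial by allylic strain so that the 8R centre fixes the absolute sense, the C6 chain trans to C3 sits equatorial, and the C6 ether reinforces the same face (hydrogen in the alkene plane, alkenyl arm anti to the new bond). C7 and C8 are set by the ene chair that places the slim alkynyl group axial and the C6 ether, the C7 arm and the C8 oxygen equatorial (at the price of an axial C5 side chain), the other chair suffering a syn-axial methyl/ether clash, which is why C6 is carried in the epimeric configuration. The step needs the aldehyde to close on the trisubstituted prenyl alkene and not on the new 1,1-disubstituted alkene at C4, which the higher nucleophilicity of the former and the inductively deactivating CH2O-benzyl group on the latter should secure.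

Step 11
Reactants: 17 (1S,2R,3R,4S,5S)-5-[(tert-butyldimethylsilyl)ethynyl]-3-(4-methoxybenzyloxy)-4-{3-[(4-methoxybenzyl)oxy]prop-1-en-2-yl}-5-methyl-2-(prop-1-en-2-yl)cyclohexan-1-ol
Product: 18 (1S,2R,3R,4S,5S)-5-ethynyl analogue of 17
Conditions: Bu4NF, THF, 0 °C
Reagents that add atoms: none
Why: Fluoride cleaves the C(sp)–Si bond (protodesilylation of a silylalkyne), no silyl ether being present at this stage.

Step 12
Reactants: 18 (1S,2R,3R,4S,5S)-5-ethynyl analogue of 17
Product: 19 (1S,2R,3R,4S,5R)-5-ethenyl-3-(4-methoxybenzyloxy)-4-{3-[(4-methoxybenzyl)oxy]prop-1-en-2-yl}-5-methyl-2-(prop-1-en-2-yl)cyclohexan-1-ol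
Conditions: H2 (1 atm), Pd/CaCO3 poisoned with Pb(OAc)2, quinoline, EtOAc, rt
Reagents that add atoms: none
Why: Poisoned palladium reduces the terminal alkyne to the vinyl group far faster than it touches the 1,1-disubstituted alkenes or the benzylic ethers (Lindlar semi-hydrogenation).

Step 13
Reactants: 20 dimethyl (R)-malate
Product: 21 methyl (R)-3,4-dihydroxybutanoate
Conditions: BH3·SMe2, NaBH4 (5 mol%), THF, 0 °C to rt; then MeOH
Reagents that add atoms: none
Why: The hydroxyl group directs borane to the neighbouring ester so that only the α-hydroxy ester is reduced (hydroxyl-directed chemoselective borane reduction), the stereocentre being untouched.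

Step 14
Reactants: 21 methyl (R)-3,4-dihydroxybutanoate
Product: 22 methyl (R)-3,4-bis(tert-butyldimethylsilyloxy)butanoate
Conditions: TBSCl, imidazole, DMF, rt
Reagents that add atoms: tert-butyldimethylsilyl chloride, CC(C)(C)[Si](C)(C)Cl
Why: Silylation of both hydroxyls prevents lactonisation and gives fluoride-labile protection for the end of the route (silyl ether formation).

Step 15
Reactants: 22 methyl (R)-3,4-bis(tert-butyldimethylsilyloxy)butanoate
Product: 25 methyl (R)-3,4-bis(tert-butyldimethylsilyloxy)-2-methylenebutanoate, via Mannich base 23 (not isolated), via ammonium iodide 24 (not isolated)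
Conditions: LiN(iPr)2, THF, −78 °C; CH2=NMe2+ I−; then MeI, MeOH; then DBU, CH2Cl2
Reagents that add atoms: Eschenmoser's salt, C=[N+](C)C.[I-]
Why: The ester enolate is aminomethylated at −78 °C, where β-elimination of silanolate should be slow, and quaternisation followed by elimination gives the acrylate (α-methylenation through a Mannich base).

Step 16
Reactants: 25 methyl (R)-3,4-bis(tert-butyldimethylsilyloxy)-2-methylenebutanoate
Product: 26 (R)-3,4-bis(tert-butyldimethylsilyloxy)-2-methylenebutanoic acid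
Conditions: LiOH, THF–MeOH–H2O, 0 °C to rt; then NaHSO4 to pH 4
Reagents that add atoms: lithium hydroxide, [Li+].[OH-]
Why: Saponification of the unhindered methyl ester leaves the silyl ethers and the stereocentre intact (ester hydrolysis).

Step 17
Reactants: 19 (1S,2R,3R,4S,5R)-5-ethenyl-3-(4-methoxybenzyloxy)-4-{3-[(4-methoxybenzyl)oxy]prop-1-en-2-yl}-5-methyl-2-(prop-1-en-2-yl)cyclohexan-1-ol; 26 (R)-3,4-bis(tert-butyldimethylsilyloxy)-2-methylenebutanoic acid
Product: 28 C8 ester of 19 with acid 26, via mixed anhydride 27 (not isolated)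
Conditions: 26, 2,4,6-trichlorobenzoyl chloride, Et3N, THF, rt; then 19, DMAP, toluene, rt
Reagents that add atoms: none
Why: Yamaguchi esterification acylates the only free hydroxyl, the equatorial C8–OH, with retention at C8.

Step 18
Reactants: 28 C8 ester of 19 with acid 26
Product: 29 C12 alcohol (isopropenyl methyl of 28 oxidised to CH2OH)
Conditions: SeO2 (0.3 equiv), t-BuOOH (3 equiv), CH2Cl2, rt
Reagents that add atoms: tert-butyl hydroperoxide, CC(C)(C)OO
Why: Selenium dioxide reacts by ene reaction and [2,3] shift at the most electron-rich alkene, the isopropenyl group, and oxidises its methyl (Riley allylic oxidation), the allyl ether alkene and the acrylate being deactivated and the vinyl group having no allylic hydrogen.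

Step 19
Reactants: 29 C12 alcohol
Product: 31 C12 carboxylic acid (2-substituted acrylic acid at C7), via enal 30 (not isolated)
Conditions: Dess–Martin periodinane, NaHCO3, CH2Cl2, 0 °C; then NaClO2, NaH2PO4, 2-methyl-2-butene, t-BuOH–H2O, rt
Reagents that add atoms: sodium chlorite, [Na+].[O-]Cl=O
Why: Periodinane oxidation gives the enal and buffered chlorite takes it to the acrylic acid without touching ethers, esters or alkenes (Dess–Martin and Pinnick oxidations).

Step 20
Reactants: 31 C12 carboxylic acid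
Product: 32 diol acid (C6–OH and C15–OH free, 6R)
Conditions: DDQ (2.5 equiv), CH2Cl2–pH 7 buffer, 0 °C to rt
Reagents that add atoms: none
Why: DDQ oxidises the electron-rich arenes and cleaves both 4-methoxybenzyl ethers while silyl ethers, esters and the acid persist (oxidative debenzylation).

Step 21
Reactants: 32 diol acid
Product: 34 C15 silyl ether of 32 (C6–OH and CO2H free), via silyl ester 33 (not isolated)
Conditions: TBSCl (2.5 equiv), imidazole, DMF, 0 °C; then K2CO3, MeOH, 0 °C
Reagents that add atoms: tert-butyldimethylsilyl chloride, CC(C)(C)[Si](C)(C)Cl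
Why: The primary allylic hydroxyl is silylated much faster than the hindered secondary C6–OH, and the silyl ester formed at the acid is cleaved again by carbonate methanolysis (selective silylation).

Step 22
Reactants: 34 C15 silyl ether of 32
Product: 35 cis-fused α-methylene-γ-lactone (C12 carboxyl to O6, configuration 6S)
Conditions: PPh3, DIAD, THF (0.005 M), 0 °C to rt
Reagents that add atoms: none
Why: Activation of C6–OH as the oxyphosphonium and intramolecular SN2 attack by the C12 carboxylate close the γ-lactone with inversion at C6 (Mitsunobu lactonisation), which sets C6 cis to the C7 substituent.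

Step 23
Reactants: 35 cis-fused α-methylene-γ-lactone
Product: 36 tris(tert-butyldimethylsilyl) ether of the target hydroxy acid
Conditions: LiOH (1.2 equiv), THF–H2O, 0 °C; then NaHSO4 to pH 5, 0 °C
Reagents that add atoms: lithium hydroxide, [Li+].[OH-]
Why: Hydroxide opens the unhindered α-methylene-γ-lactone by acyl–oxygen cleavage much faster than it attacks the hindered, α-branched C8 acrylate (chemoselective saponification), so that C6 keeps its new configuration.

Step 24
Reactants: 36 tris(tert-butyldimethylsilyl) ether of the target hydroxy acid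
Product: 37 target acid, (5S,6S,7S,8S,10R) ring configuration with the (R)-3,4-dihydroxy-2-methylenebutanoate at O8
Conditions: HF·pyridine, pyridine, THF, 0 °C to rt
Reagents that add atoms: none
Why: Pyridine-buffered fluoride removes the three silyl ethers near neutral pH (desilylation), where neither lactonisation of the cis-hydroxy acid nor transesterification within the side chain is expected.

Compound list
1 | (Z)-3-methylpent-2-en-4-yn-1-ol | C#C/C(C)=C\CO | starting material
2 | (Z)-O,C-bis(tert-butyldimethylsilyl) derivative of 1 | CC(C)(C)[Si](C)(C)C#C/C(C)=C\CO[Si](C)(C)C(C)(C)C | intermediate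
3 | (Z)-5-(tert-butyldimethylsilyl)-3-methylpent-2-en-4-yn-1-ol | CC(C)(C)[Si](C)(C)C#C/C(C)=C\CO | intermediate
4 | (Z)-5-(tert-butyldimethylsilyl)-3-methylpent-2-en-4-ynal | CC(C)(C)[Si](C)(C)C#C/C(C)=C\C=O | intermediate
5 | allenylboronic acid pinacol ester | C=C=CB1OC(C)(C)C(C)(C)O1 | starting material
6 | (4R,5Z)-8-(tert-butyldimethylsilyl)-6-methyloct-5-ene-1,7-diyn-4-ol | C#CC[C@@H](O)/C=C(C)\C#C[Si](C)(C)C(C)(C)C | intermediate
7 | (4R,5Z)-8-(tert-butyldimethylsilyl)-6-methyl-4-(triethylsilyloxy)oct-5-ene-1,7-diyne | C#CC[C@@H](O[Si](CC)(CC)CC)/C=C(C)\C#C[Si](C)(C)C(C)(C)C | intermediate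
8 | 3-methylbut-2-enal | CC(C)=CC=O | starting material
9 | (4S,8R,9Z)-12-(tert-butyldimethylsilyl)-2,10-dimethyl-8-(triethylsilyloxy)dodeca-2,9-diene-5,11-diyn-4-ol | CC(C)=C[C@H](O)C#CC[C@@H](O[Si](CC)(CC)CC)/C=C(C)\C#C[Si](C)(C)C(C)(C)C | intermediate
10 | sodium cyclic alkoxy(alkenyl)bis(2-methoxyethoxy)aluminate from 9 (aluminium on C6, cis to C4) | [Na+].COCCO[Al-]1(OCCOC)O[C@@H](C=C(C)C)C=C1C[C@@H](O[Si](CC)(CC)CC)/C=C(C)\C#C[Si](C)(C)C(C)(C)C | intermediate
11 | (4S,5Z,8R,9Z)-12-(tert-butyldimethylsilyl)-6-iodo-2,10-dimethyl-8-(triethylsilyloxy)dodeca-2,5,9-trien-11-yn-4-ol | CC(C)=C[C@H](O)/C=C(I)/C[C@@H](O[Si](CC)(CC)CC)/C=C(C)\C#C[Si](C)(C)C(C)(C)C | intermediate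
12 | (4S,5Z,8R,9Z)-12-(tert-butyldimethylsilyl)-6-(hydroxymethyl)-2,10-dimethyl-8-(triethylsilyloxy)dodeca-2,5,9-trien-11-yn-4-ol | CC(C)=C[C@H](O)/C=C(CO)/C[C@@H](O[Si](CC)(CC)CC)/C=C(C)\C#C[Si](C)(C)C(C)(C)C | intermediate
13 | bis(4-methoxybenzyl) ether of 12 (4S,5Z,8R,9Z) | CC(C)=C[C@H](OCc1ccc(OC)cc1)/C=C(COCc1ccc(OC)cc1)/C[C@@H](O[Si](CC)(CC)CC)/C=C(C)\C#C[Si](C)(C)C(C)(C)C | intermediate
14 | (4S,5Z,8R,9Z)-12-(tert-butyldimethylsilyl)-4-(4-methoxybenzyloxy)-6-[(4-methoxybenzyloxy)methyl]-2,10-dimethyldodeca-2,5,9-trien-11-yn-8-ol (numbering of 12) | CC(C)=C[C@H](OCc1ccc(OC)cc1)/C=C(COCc1ccc(OC)cc1)/C[C@@H](O)/C=C(C)\C#C[Si](C)(C)C(C)(C)C | intermediate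
15 | potassium enolate of aldehyde 16 | CC(C)(C)[Si](C)(C)C#C[C@@](C)(C=C[O-])[C@@H](C(=C)COCc1ccc(OC)cc1)[C@@H](OCc1ccc(OC)cc1)C=C(C)C.[K+] | intermediate
16 | (3S,4S,5S)-3-[(tert-butyldimethylsilyl)ethynyl]-5-(4-methoxybenzyloxy)-4-{3-[(4-methoxybenzyl)oxy]prop-1-en-2-yl}-3,7-dimethyloct-6-enal | CC(C)(C)[Si](C)(C)C#C[C@@](C)(CC=O)[C@@H](C(=C)COCc1ccc(OC)cc1)[C@@H](OCc1ccc(OC)cc1)C=C(C)C | intermediate
17 | (1S,2R,3R,4S,5S)-5-[(tert-butyldimethylsilyl)ethynyl]-3-(4-methoxybenzyloxy)-4-{3-[(4-methoxybenzyl)oxy]prop-1-en-2-yl}-5-methyl-2-(prop-1-en-2-yl)cyclohexan-1-ol | CC(C)(C)[Si](C)(C)C#C[C@@]1(C)C[C@H](O)[C@@H](C(C)=C)[C@H](OCc2ccc(OC)cc2)[C@@H]1C(=C)COCc1ccc(OC)cc1 | intermediate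
18 | (1S,2R,3R,4S,5S)-5-ethynyl-3-(4-methoxybenzyloxy)-4-{3-[(4-methoxybenzyl)oxy]prop-1-en-2-yl}-5-methyl-2-(prop-1-en-2-yl)cyclohexan-1-ol | C#C[C@@]1(C)C[C@H](O)[C@@H](C(C)=C)[C@H](OCc2ccc(OC)cc2)[C@@H]1C(=C)COCc1ccc(OC)cc1 | intermediate
19 | (1S,2R,3R,4S,5R)-5-ethenyl-3-(4-methoxybenzyloxy)-4-{3-[(4-methoxybenzyl)oxy]prop-1-en-2-yl}-5-methyl-2-(prop-1-en-2-yl)cyclohexan-1-ol | C=C[C@@]1(C)C[C@H](O)[C@@H](C(C)=C)[C@H](OCc2ccc(OC)cc2)[C@@H]1C(=C)COCc1ccc(OC)cc1 | intermediate
20 | dimethyl (R)-malate | COC(=O)C[C@@H](O)C(=O)OC | starting material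
21 | methyl (R)-3,4-dihydroxybutanoate | COC(=O)C[C@@H](O)CO | intermediate
22 | methyl (R)-3,4-bis(tert-butyldimethylsilyloxy)butanoate | COC(=O)C[C@@H](O[Si](C)(C)C(C)(C)C)CO[Si](C)(C)C(C)(C)C | intermediate
23 | methyl (3R)-3,4-bis(tert-butyldimethylsilyloxy)-2-[(dimethylamino)methyl]butanoate (C2 epimers) | COC(=O)C(CN(C)C)[C@@H](O[Si](C)(C)C(C)(C)C)CO[Si](C)(C)C(C)(C)C | intermediate
24 | trimethylammonium iodide from 23 | COC(=O)C(C[N+](C)(C)C)[C@@H](O[Si](C)(C)C(C)(C)C)CO[Si](C)(C)C(C)(C)C.[I-] | intermediate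
25 | methyl (R)-3,4-bis(tert-butyldimethylsilyloxy)-2-methylenebutanoate | COC(=O)C(=C)[C@@H](O[Si](C)(C)C(C)(C)C)CO[Si](C)(C)C(C)(C)C | intermediate
26 | (R)-3,4-bis(tert-butyldimethylsilyloxy)-2-methylenebutanoic acid | C=C(C(=O)O)[C@@H](O[Si](C)(C)C(C)(C)C)CO[Si](C)(C)C(C)(C)C | intermediate
27 | mixed anhydride of 26 with 2,4,6-trichlorobenzoic acid | C=C(C(=O)OC(=O)c1c(Cl)cc(Cl)cc1Cl)[C@@H](O[Si](C)(C)C(C)(C)C)CO[Si](C)(C)C(C)(C)C | intermediate
28 | C8 ester of 19 with 26; ring (5S,6R,7R,8S,10R), side chain R | C=C[C@@]1(C)C[C@H](OC(=O)C(=C)[C@@H](O[Si](C)(C)C(C)(C)C)CO[Si](C)(C)C(C)(C)C)[C@@H](C(C)=C)[C@H](OCc2ccc(OC)cc2)[C@@H]1C(=C)COCc1ccc(OC)cc1 | intermediate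
29 | as 28 with the C7 substituent 3-hydroxyprop-1-en-2-yl | C=C[C@@]1(C)C[C@H](OC(=O)C(=C)[C@@H](O[Si](C)(C)C(C)(C)C)CO[Si](C)(C)C(C)(C)C)[C@@H](C(=C)CO)[C@H](OCc2ccc(OC)cc2)[C@@H]1C(=C)COCc1ccc(OC)cc1 | intermediate
30 | as 28 with the C7 substituent 3-oxoprop-1-en-2-yl (enal) | C=C[C@@]1(C)C[C@H](OC(=O)C(=C)[C@@H](O[Si](C)(C)C(C)(C)C)CO[Si](C)(C)C(C)(C)C)[C@@H](C(=C)C=O)[C@H](OCc2ccc(OC)cc2)[C@@H]1C(=C)COCc1ccc(OC)cc1 | intermediate
31 | as 28 with the C7 substituent 1-carboxyethenyl (acrylic acid) | C=C[C@@]1(C)C[C@H](OC(=O)C(=C)[C@@H](O[Si](C)(C)C(C)(C)C)CO[Si](C)(C)C(C)(C)C)[C@@H](C(=C)C(=O)O)[C@H](OCc2ccc(OC)cc2)[C@@H]1C(=C)COCc1ccc(OC)cc1 | intermediate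
32 | diol acid: 31 without both 4-methoxybenzyl groups; ring (5S,6R,7S,8S,10R) | C=C[C@@]1(C)C[C@H](OC(=O)C(=C)[C@@H](O[Si](C)(C)C(C)(C)C)CO[Si](C)(C)C(C)(C)C)[C@@H](C(=C)C(=O)O)[C@H](O)[C@@H]1C(=C)CO | intermediate
33 | C15 silyl ether and C12 silyl ester of 32 | C=C[C@@]1(C)C[C@H](OC(=O)C(=C)[C@@H](O[Si](C)(C)C(C)(C)C)CO[Si](C)(C)C(C)(C)C)[C@@H](C(=C)C(=O)O[Si](C)(C)C(C)(C)C)[C@H](O)[C@@H]1C(=C)CO[Si](C)(C)C(C)(C)C | intermediate
34 | C15 tert-butyldimethylsilyl ether of 32 (C6–OH and CO2H free) | C=C[C@@]1(C)C[C@H](OC(=O)C(=C)[C@@H](O[Si](C)(C)C(C)(C)C)CO[Si](C)(C)C(C)(C)C)[C@@H](C(=C)C(=O)O)[C@H](O)[C@@H]1C(=C)CO[Si](C)(C)C(C)(C)C | intermediate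
35 | cis-fused α-methylene-γ-lactone between C12 and O6; ring (5S,6S,7R,8S,10R) | C=C[C@@]1(C)C[C@H](OC(=O)C(=C)[C@@H](O[Si](C)(C)C(C)(C)C)CO[Si](C)(C)C(C)(C)C)[C@H]2C(=C)C(=O)O[C@H]2[C@@H]1C(=C)CO[Si](C)(C)C(C)(C)C | intermediate
36 | tris(tert-butyldimethylsilyl) ether of the target (O15, O3', O4'); ring (5S,6S,7S,8S,10R) | C=C[C@@]1(C)C[C@H](OC(=O)C(=C)[C@@H](O[Si](C)(C)C(C)(C)C)CO[Si](C)(C)C(C)(C)C)[C@@H](C(=C)C(=O)O)[C@@H](O)[C@@H]1C(=C)CO[Si](C)(C)C(C)(C)C | intermediate
37 | 2-{(1S,2S,3S,4R,6S)-2-hydroxy-... cyclohexyl}acrylic acid target: ring (5S,6S,7S,8S,10R), O8 ester of (R)-3,4-dihydroxy-2-methylenebutanoic acid | C=C[C@@]1(C)C[C@H](OC(=O)C(=C)[C@@H](O)CO)[C@@H](C(=C)C(=O)O)[C@@H](O)[C@@H]1C(=C)CO | target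

Total step count: 24 (20 in the main line, 4 for the side-chain acid 26). Longest linear sequence: 20 steps (steps 1–12 and 17–24).

Steps most likely to fail

Step 10. The process at risk is the second stage: once the [3,3] shift has delivered the aldehyde, it may cyclise through the new 1,1-disubstituted alkene at C4 (re-forming a C3–C8 bond) instead of the prenyl alkene, or the Lewis acid may strip a 4-methoxybenzyl ether. The fallback sets out from 14. The rearrangement is run alone (KH, 18-crown-6, THF; AcOH) and aldehyde 16 is isolated. Selenium-catalysed ene-chlorination of its most electron-rich alkene (N-chlorosuccinimide, PhSeCl cat., CH2Cl2) gives the transposed allylic chloride, (3S,4S,5R)-3-[(tert-butyldimethylsilyl)ethynyl]-6-chloro-5-(4-methoxybenzyloxy)-4-{3-[(4-methoxybenzyl)oxy]prop-1-en-2-yl}-3,7-dimethyloct-7-enal F1. An intramolecular Nozaki–Hiyama–Kishi allylation (CrCl2, THF, high dilution) then closes C7–C8 through the allylchromium, which is far more nucleophilic than any alkene present and reacts at its substituted terminus through a chair. The route is rejoined at 17.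

Step 18. The process at risk is site selectivity of the allylic oxidation (attack at the C15 methylene or a ring methine) and over-oxidation. The fallback sets out from 28: the same ene-chlorination (N-chlorosuccinimide, PhSeCl cat., CH2Cl2) converts the isopropenyl group into the 2-(chloromethyl)allyl compound, the C7 3-chloroprop-1-en-2-yl analogue of 28 F2, which trimethylamine N-oxide in DMSO oxidises to the enal. This is compound 30, where the route is rejoined before the chlorite oxidation to 31.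

Step 22. The process at risk is elimination at the hindered C6 oxyphosphonium, or activation of the acid instead of the alcohol, which would lactonise with retention. The fallback sets out from 34. The acid is masked as the allyl ester of 34 F3 (allyl bromide, Cs2CO3, DMF) and C6–OH is converted into the C6 methanesulfonate of that allyl ester F4 (MsCl, Et3N, CH2Cl2). Pd(PPh3)4 with morpholine frees the carboxylate, which on warming with Cs2CO3 in MeCN displaces the sulfonate intramolecularly with inversion. The route is rejoined at 35.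

Further compounds
F1 | step 10 | (3S,4S,5R)-3-[(tert-butyldimethylsilyl)ethynyl]-6-chloro-5-(4-methoxybenzyloxy)-4-{3-[(4-methoxybenzyl)oxy]prop-1-en-2-yl}-3,7-dimethyloct-7-enal (C6 epimers) | CC(C)(C)[Si](C)(C)C#C[C@@](C)(CC=O)[C@@H](C(=C)COCc1ccc(OC)cc1)[C@@H](OCc1ccc(OC)cc1)C(Cl)C(C)=C
F2 | step 18 | C7 3-chloroprop-1-en-2-yl analogue of 28 | C=C[C@@]1(C)C[C@H](OC(=O)C(=C)[C@@H](O[Si](C)(C)C(C)(C)C)CO[Si](C)(C)C(C)(C)C)[C@@H](C(=C)CCl)[C@H](OCc2ccc(OC)cc2)[C@@H]1C(=C)COCc1ccc(OC)cc1
F3 | step 22 | allyl ester of 34 | C=C[C@@]1(C)C[C@H](OC(=O)C(=C)[C@@H](O[Si](C)(C)C(C)(C)C)CO[Si](C)(C)C(C)(C)C)[C@@H](C(=C)C(=O)OCC=C)[C@H](O)[C@@H]1C(=C)CO[Si](C)(C)C(C)(C)C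
F4 | step 22 | C6 methanesulfonate of the allyl ester of 34 | C=C[C@@]1(C)C[C@H](OC(=O)C(=C)[C@@H](O[Si](C)(C)C(C)(C)C)CO[Si](C)(C)C(C)(C)C)[C@@H](C(=C)C(=O)OCC=C)[C@H](OS(C)(=O)=O)[C@@H]1C(=C)CO[Si](C)(C)C(C)(C)C
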